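Saturday's run, with D at 1200 mM, and Thursday's, with D at 11 mM, end close together, and you want to know what happens in the flasks around them.

| flask | D | J | Z | remark | time |
|---|---|---|---|---|---|
| Thursday's | 11 mM (in portions, 4) | 0.50 equiv | 1.4 mM (held) | run made earlier; portions every 1.0 min |  |
| Saturday's | 1200 mM (in portions, 4) | 0.50 equiv | 1.4 mM (held) | run made earlier; portions every 1.0 min |  |
| south | 20 mM (in portions, 4) | 0.500 equiv | 1.4 mM (held) | the portions of D follow each other after 1.0 min, the first at the start | 1.0 h |
| east | 60 mM (in portions, 4) | 0.500 equiv | 1.4 mM (held) | the portions of D follow each other after 1.0 min, the first at the start | 1.0 h |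
| south-east | 200 mM (in portions, 4) | 0.500 equiv | 1.4 mM (held) | the portions of D follow each other after 1.0 min, the first at the start | 1.0 h |
| north | 500 mM (in portions, 4) | 0.500 equiv | 1.4 mM (held) | the portions of D follow each other after 1.0 min, the first at the start | 1.0 h |
| north-east | 1500 mM (in portions, 4) | 0.500 equiv | 1.4 mM (held) | the portions of D follow each other after 1.0 min, the first at the start | 1.0 h |

- Thursday's (time / min: Q / %, G / %, D / %): 2.00: 7, 11, 30; 6.00: 35, 21, 32; 10.0: 50, 25, 17; 15.0: 63, 31, 6; 25.0: 62, 36, 2; 30.0: 67, 33, 1
- Saturday's (time / min: Q / %, G / %, D / %): 2.00: 7, 10, 36; 6.00: 21, 14, 46; 10.0: 34, 16, 32; 15.0: 48, 24, 20; 25.0: 61, 32, 4; 30.0: 66, 35, 1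

(each reading ± 2 percentage points)

- at the start none of Z is in solution
- "hardly changes" means that all values lie within two and a half points (for a concentration: within two and a half percent of the largest)

- share of Q in all that became Q or G for south, east, south-east, north, north-east, in this order
- the course of these numbers from the first flask to the last (rises, then falls / falls all the way / rises all the way / hardly changes / falls, then rises)

Build the flask up one process at a time. Take the main step first, as a working assumption: each D becomes Q and each J becomes G, side by side. The charge then gives the share, because with J at 0.500 equiv, Q takes 66.7% of what forms. The last readings fit this within the scatter of 2 percentage points: Q 67% and G 33% on Thursday, Q 66% and G 35% on Saturday.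

Now add time. Late in Saturday's run, D falls from 20% at 15.0 min to 4% at 25.0 min, which reads as 4.31 min. This is the clearing half-life, the time in which the D still present halves, and it is a rough reading, given the scatter on so small a value. The last portion goes in at 3.00 min, far earlier than the end of the 1.0 h, so the flask has about 13.9 clearing half-lives to finish in.

Last, add the size of the charge. At 10.0 min Saturday's D reads 32%, more than Thursday's 17%, and it comes near that level only at 15.0 min. That lag of about 5.00 min costs 1.16 clearing half-lives out of the 13.9. North-east lies beyond Saturday's charge, so its lag is a stretch of the readings, but your count still leaves room. You therefore reckon about 66.7% in each flask, with a flat course.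

The forecast gives 67% for south, 67% for north-east and the course hardly changes: “A hump or dip between the two ends is possible, but nothing in the data points to one”.

The flasks give 66.3%, 66.3%, 66.2%, 66.2% and 66.1% from south to north-east, and the course hardly changes.

    L + J → G (k = 2.16 /M/s)
    D ⇌ J (K = 0.460, k = 0.00113 /s)
    Z ⇌ L, rate k3*(csat - [L]) (kL = 2.43 /s)
    D + L → Q (k = 1.92 /M/s)

L is the dissolved reagent, and the flat row hides its movement: at 0.0500 h, just before the last addition, north-east held [L] at 0.615 mM, against 1.40 mM at 1.00 h. Now count once more in north-east, starting from D at 2.96% at 0.500 h. The 6.96 clearing half-lives still to run leave 0.0238%, and the flask holds 0.0212% at 1.00 h.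

(The data come from a simulation on assumed constants.)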